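**Early entries.**

| flask | starting material | protic impurity | remark | time |
|---|---|---|---|---|
| red | 1.5 M | 0.15 M | run made earlier |  |
| violet | 1.5 M | 0.10 M | run made earlier |  |
| amber | 1.5 M | 0.22 M | run made earlier |  |
| grey | 3 M | 0.15 M | run made earlier |  |
| Thursday's | 1.5 M | 0.150 M | one stirred flow tank at steady state, fed with the mixture as stated, mean residence time 500 min |  |
| Monday's | 1.5 M | 0.150 M | plug flow through a tube for 50 min, no back-mixing | 50 min |
| Friday's | 1.5 M | 0.150 M | a closed flask charged with all of it at once and left for 50 min | 50 min |
| Tuesday's | 1.5 M | 0.150 M | a single well-mixed tank run continuously and read at steady state, 50 min in it on average |  |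



| run | time / min | single ring / % | open dimer / % |
|---|---|---|---|
| red | 1.50 | 7 | 5 |
| red | 5.00 | 20 | 7 |
| red | 8.00 | 28 | 12 |
| red | 12.0 | 35 | 12 |
| red | 20.0 | 42 | 12 |
| red | 25.0 | 47 | 11 |
| red | 30.0 | 50 | 7 |
| violet | 2.50 | 12 | 8 |
| violet | 8.00 | 30 | 10 |
| violet | 15.0 | 41 | 9 |
| violet | 20.0 | 44 | 10 |
| violet | 30.0 | 52 | 6 |
| violet | 40.0 | 59 | 5 |
| violet | 50.0 | 61 | 4 |
| amber | 4.00 | 16 | 8 |
| amber | 6.00 | 20 | 7 |
| amber | 10.0 | 31 | 9 |
| amber | 15.0 | 38 | 4 |
| amber | 20.0 | 41 | 8 |
| amber | 30.0 | 50 | 6 |
| amber | 50.0 | 58 | 5 |
| grey | 10.0 | 28 | 17 |
| grey | 20.0 | 37 | 11 |
| grey | 30.0 | 44 | 10 |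
| grey | 40.0 | 45 | 8 |
| grey | 50.0 | 49 | 3 |

(each reading ± 1.5 percentage points)

- in percentages every species weighs as the starting material in it: one open dimer or ring dimer counts as two
- in percentages every species weighs as the starting material in it: one open trimer counts as three
- the stated concentrations are those of everything mixed, before any reaction; amounts are the same in each set-up
- the analysis behind the earlier runs scatters by 1.5 percentage points, standard deviation
- the earlier runs were made in a closed, stirred flask

1. the set-up with the highest share of single ring in all that became single ring or open dimer or open trimer or ring dimer, at the outlet or at the end ("none" if the first two lie within 2 percentage points) (Thursday's / Monday's / Friday's / Tuesday's / none)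
2. share of single ring in all that became single ring or open dimer or open trimer or ring dimer, at the outlet or at the end, Thursday's
3. share of single ring in all that became single ring or open dimer or open trimer or ring dimer, at the outlet or at the end, Monday's
4. share of single ring in all that became single ring or open dimer or open trimer or ring dimer, at the outlet or at the end, Friday's
5. share of single ring in all that became single ring or open dimer or open trimer or ring dimer, at the outlet or at the end, Tuesday's

In the red run at 1.50 min I read 7% of the charge as single ring and 5% as open dimer. I kept these figures as fractions of the charge, as a ledger for the starting material: single ring, open dimer, open trimer, ring dimer, starting material still unspent, and whatever the protic impurity consumes.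

**The bill.** I booked the last entry by counting turnovers, assuming one mole of starting material lost per mole of protic impurity, the limiting reagent of such a step. The impurity bill, 10.0% of the charge for Monday's and Friday's, is protic impurity charged over starting material charged. The runs hint at it. Amber's bill was 14.7% and violet's 6.67%, and at 50.0 min amber read 3 percentage points less single ring, against a scatter of 1.5 points per reading.

**The forecast.** It chose Thursday's, giving 95% there, 64% for Monday's, 64% for Friday's and 76% for Tuesday's, and it held that “the protic impurity has no visible effect”. I parted from it there. Taking single ring at 59.5%, the mean of violet and amber, its Friday's share implied a denominator of 93.0%. I assumed that material billed to the impurity reaches none of the four products, so I subtracted the bill and reckoned 71.7% for Friday's. Monday's tube has no back-mixing and the same time, so I gave it the same figure. I reckoned no tank figures of my own.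

**The result.** The simulation gave 97.6% for Thursday's, 73.3% for Monday's, 73.3% for Friday's and 85.0% for Tuesday's, so Thursday's was best.

    starting material → single ring (k = 9.90 × 10⁻⁴ s⁻¹)
    2 starting material → open dimer (k = 2.79 × 10⁻⁴ M⁻¹ s⁻¹)
    starting material + open dimer → open trimer (k = 7.35 × 10⁻⁴ M⁻¹ s⁻¹)
    open dimer → ring dimer (k = 3.97 × 10⁻⁴ s⁻¹)
    starting material ⇌ dormant form (K = 0.434, k = 7.22 × 10⁻⁴ s⁻¹)
    starting material + protic impurity → quenched substrate (k = 0.00953 M⁻¹ s⁻¹)

**The bill paid.** Friday's flask held 10.0% of quenched substrate at the end, matching the bill of 10.0%, and half of that step's turnover up to the end was done by 0.890 min, far shorter than the 50 min of the run. The neighbouring flask charged with 0.60 M of starting material carried a bill of 25.0%, ended with 24.2% of quenched substrate, and gave a share of 88.0%.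

(The earlier runs and the new flask are calculated for substances that don't exist; the scatter is artificial.)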